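**Retrosynthetic overview**
1. Feature: in the oxepane (C1–C14–C15–C16–O–C3–C2) the ring oxygen lies between the fully substituted C3 and the C16 methylene. Removing it leaves a cyclohexanone (C16=O) whose more substituted α-carbon is C3, which is the retron of a Baeyer–Villiger ring expansion.
2. Endgame: the C6–C7 bond (Nozaki–Hiyama–Kishi) closes the oxonene last. The (Z)-iodoalkene comes from a C8 aldehyde, and the oxepane ether comes from the ε-lactone by reductive acetylation and silane reduction.
3. Tricyclic C16 ketone: the C15 methyl comes from α-methylenation and face-selective hydrogenation. C11 and C12 come from convex-face hydroboration, oxidation and reduction. The tetrahydrofuran comes from 5-exo iodoetherification of C2–OH onto an axial C10 vinyl group.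
4. trans-Decalin: the target has H1/H14 trans, but a [4+2] addition to the ring alkene C1=C14 can only give a cis fusion. C10 is therefore left unsubstituted in the cycloaddition, C1 is epimerised afterwards, and C10 is set later by axial cuprate addition. Ring B with C3 comes from desymmetrised 2-allyl-2-methylcyclohexane-1,3-dione.
5. Order of rings: carbocycle B (purchased) → cyclohexane A → tetrahydrofuran → oxepane (B expanded by one oxygen) → oxonene.

Key step: step 23

Numbering: C1 and C10 are the CH atoms common to the cyclohexane (ring A) and the tetrahydrofuran. C2 and C9 are the O-bearing CH atoms of the tetrahydrofuran, with C2 next to C3. C3 is the O-bearing quaternary carbon. C4–C5 are the CH2CH2 unit, C6 is the carbinol, and C7=C8 is the alkene. C11 is CH–OAc, C12 is CH–CH3, C13 is CH2, and C14 is the ring CH bearing C15. C15–C16 is the CH(CH3)–CH2O unit. Ring B is the carbocycle C1–C14–C15–C16–C3–C2.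

Assumption: a ketoreductase that reduces dione 3 to the (2R,3S) ketol (hydroxyl cis to methyl) can be found in a commercial enzyme panel.

**Step 1**
Reactants: 1 2-methylcyclohexane-1,3-dione; 2 allyl bromide
Product: 3 2-allyl-2-methylcyclohexane-1,3-dione
Conditions: NaOH (1 M aq), rt
Reagents that add atoms: none
Why: C-alkylation of the 1,3-dione enolate with a reactive allylic halide in water (enolate alkylation) gives the achiral 2,2-disubstituted dione whose quaternary carbon is the future C3 and whose two carbonyls (C2 and C16) are enantiotopic.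

**Step 2**
Reactants: 3 2-allyl-2-methylcyclohexane-1,3-dione
Product: 4 (2R,3S)-2-allyl-3-hydroxy-2-methylcyclohexan-1-one (ketone = C2, quaternary carbon = C3, carbinol = C16; OH cis to CH3)
Conditions: ketoreductase, NADP+, i-PrOH/phosphate buffer pH 7, 30 °C
Reagents that add atoms: none
Why: Enzymatic desymmetrising ketone reduction, a known reaction of 2,2-disubstituted cyclic 1,3-diones, delivers hydride to one face of one enantiotopic carbonyl and thereby fixes C3 (R here) together with a temporary C16 carbinol (S; OH cis to CH3 and trans to the allyl chain), any diastereomeric ketol being removed by chromatography.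

**Step 3**
Reactants: 4 (2R,3S)-ketol
Product: 5 (2R,3S)-2-allyl-3-(benzyloxy)-2-methylcyclohexan-1-one
Conditions: BnOC(=NH)CCl3, TfOH (cat.), CH2Cl2/cyclohexane, 0 °C → rt
Reagents that add atoms: benzyl 2,2,2-trichloroacetimidate ClC(Cl)(Cl)C(=N)OCc1ccccc1
Why: Acid-catalysed O-benzylation with the trichloroacetimidate avoids the basic conditions under which the β-hydroxy ketone would suffer retro-aldol cleavage and with it loss of C3.

**Step 4**
Reactants: 5 benzyl ether
Product: 7 (2R,3S)-3-(benzyloxy)-2-(3-hydroxypropyl)-2-methylcyclohexan-1-one, via B-alkyl-9-BBN adduct 6 (not isolated)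
Conditions: 9-BBN, THF, 0 °C → rt; then H2O2, NaOH, 0 °C
Reagents that add atoms: hydrogen peroxide OO
Why: Hydroboration–oxidation with 9-BBN is anti-Markovnikov and much faster at the terminal alkene than at the α-quaternary ketone, so the allyl group becomes the C4–C5–C6–OH chain.

**Step 5**
Reactants: 7 primary alcohol
Product: 8 (2R,3S)-3-(benzyloxy)-2-[3-(tert-butyldiphenylsilyloxy)propyl]-2-methylcyclohexan-1-one
Conditions: TBDPSCl, imidazole, CH2Cl2, rt
Reagents that add atoms: tert-butyldiphenylsilyl chloride CC(C)(C)[Si](Cl)(c1ccccc1)c1ccccc1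
Why: Routine silylation of the primary alcohol; the TBDPS ether tolerates the Brønsted and Lewis acids, SmI2, hydrogenations and peracid used later.

**Step 6**
Reactants: 8 TBDPS ether
Product: 10 (5S,6R)-5-(benzyloxy)-6-[3-(tert-butyldiphenylsilyloxy)propyl]-6-methylcyclohex-2-en-1-one, via lithium enolate 9 (not isolated)
Conditions: LDA, THF, −78 °C; then PhS(Cl)=N-t-Bu, −78 °C
Reagents that add atoms: none
Why: Mukaiyama dehydrogenation: C3 is quaternary, so LDA can only form the C1 enolate, which attacks sulfur of the sulfinimidoyl chloride and loses the sulfenamide by syn elimination at low temperature to give the C1=C14 enone without touching C3 or C16.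

**Step 7**
Reactants: 11 but-3-en-2-one
Product: 12 2-(tert-butyldimethylsilyloxy)buta-1,3-diene
Conditions: TBSOTf, Et3N, Et2O, 0 °C
Reagents that add atoms: tert-butyldimethylsilyl triflate CC(C)(C)[Si](C)(C)OS(=O)(=O)C(F)(F)F
Why: Soft enolisation and O-silylation of the enone gives the cross-conjugated 2-silyloxydiene C10=C11–C12(OTBS)=C13.

**Step 8**
Reactants: 10 enone; 12 silyloxydiene
Product: 14 trans-fused octalone (C2 ketone; C11=C12 TBS enol ether; H1/H14 trans; C13 on the face of the C4 chain), via cis adduct 13 (not isolated)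
Conditions: Tf2NH (10 mol %), CH2Cl2, −78 → −40 °C; then DBU, toluene, 60 °C
Reagents that add atoms: none
Why: Acid-catalysed Diels–Alder reaction of a 2-silyloxydiene with a cyclohexenone (Mukaiyama–Michael/Michael in the stepwise limit) bonds the nucleophilic terminus C13 to the β-carbon C14 ("para" orientation) on the face anti to the C16 benzyloxy group and the axial C3 methyl, which sets C14, and base-catalysed epimerisation at C1, the only enolisable stereocentre, then turns the necessarily cis adduct into the more stable trans-1-decalone with H1 anti to H14.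

**Step 9**
Reactants: 14 trans-fused octalone
Product: 15 equatorial C2 alcohol (OH cis to the C4 chain, anti to C16–OBn)
Conditions: SmI2, H2O, THF, 0 °C
Reagents that add atoms: none
Why: Samarium diiodide (ketyl) reduction gives the thermodynamically preferred equatorial C2 alcohol, anti to the axial C16 benzyloxy group, where hydride reagents would be hampered on both faces, and the silyl enol ether keeps C12 out of the reaction.

**Step 10**
Reactants: 15 alcohol
Product: 16 hydroxy enone (C12 ketone, C10=C11)
Conditions: Pd(OAc)2 (1.1 equiv), MeCN, rt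
Reagents that add atoms: none
Why: Saegusa–Ito oxidation: palladation at C11 and β-hydride loss from C10 convert the regiodefined silyl enol ether into the C10=C11–C12=O enone, and the hindered secondary alcohol is not oxidised at room temperature.

**Step 11**
Reactants: 16 hydroxy enone
Product: 18 C10-vinyl C11=C12 enol triflate (vinyl axial and cis to C2 on ring A), via magnesium enolate 17 (not isolated)
Conditions: CH2=CHMgBr (3.5 equiv), CuBr·SMe2 (30 mol %), THF, −78 → −40 °C; then Comins' reagent, −78 → 0 °C; aqueous work-up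
Reagents that add atoms: vinylmagnesium bromide C=C[Mg]Br; Comins' reagent O=S(=O)(N(c1ccc(Cl)cn1)S(=O)(=O)C(F)(F)F)C(F)(F)F
Why: Copper-catalysed conjugate addition with enolate O-triflation: on the rigid trans-decalin the vinyl group attacks C10 along the axial trajectory anti to the axial H1 (the course known from 1α-alkylation of steroidal 1-en-3-ones), which places C9 cis to C2, the regiodefined C11=C12 enolate is captured by the triflimide, and the hindered C2 alkoxide is returned as the alcohol on work-up.

**Step 12**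
Reactants: 18 vinyl enol triflate
Product: 19 tricyclic iodomethyl tetrahydrofuran (O bridges C2 and C9; CH2I cis to H10 and to C3)
Conditions: I2, NaHCO3, MeCN, 0 °C
Reagents that add atoms: iodine II
Why: 5-exo-trig iodoetherification: the vinyl group reacts in the rotamer with H10 eclipsing C9=C8 (minimal allylic strain), the C2 hydroxyl attacks C9 from the C1 side anti to the iodonium ion so that CH2I ends cis to H10 and to C3, ring A as a cyclohexene can flatten to a sofa to accept the cis fusion, and the electron-poor enol triflate is inert to iodine.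

**Step 13**
Reactants: 19 iodide
Product: 20 C8 pivalate
Conditions: CsOPiv, DMF, 70 °C
Reagents that add atoms: caesium pivalate [Cs+].CC(C)(C)C([O-])=O
Why: SN2 displacement of the primary iodide by a weakly basic carboxylate puts a robust ester on O8 with little risk of E2 elimination to the exocyclic enol ether.

**Step 14**
Reactants: 20 enol triflate
Product: 21 C11=C12(CH3) alkene
Conditions: Me2CuLi, THF, −20 → 0 °C
Reagents that add atoms: lithium dimethylcuprate [Li+].C[Cu-]C
Why: Cross-coupling of an enol triflate with a Gilman cuprate replaces OTf by CH3 without moving the double bond, and the pivalate and the ethers are inert at low temperature.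

**Step 15**
Reactants: 21 alkene
Product: 23 11-epi alcohol (C11–OH trans to C9; C12–CH3 cis to C9), via alkylborane 22 (not isolated)
Conditions: BH3·THF, THF, 0 °C → rt; then H2O2, NaOH, 0 °C
Reagents that add atoms: hydrogen peroxide OO
Why: Hydroboration–oxidation: boron goes to the less substituted C11 and the syn addition takes place on the convex face of the cis-fused hydroisobenzofuran, anti to the pseudoaxial C9, which sets C12 (new H12 cis to H10, CH3 cis to C9) and gives the C11 alcohol with the configuration opposite to the target.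

**Step 16**
Reactants: 23 11-epi alcohol
Product: 24 C11 ketone
Conditions: DMP, NaHCO3, CH2Cl2, 0 °C → rt
Reagents that add atoms: none
Why: Buffered Dess–Martin oxidation gives the C11 ketone under non-basic conditions so that the flanking stereocentres C10 and C12 are not epimerised.

**Step 17**
Reactants: 24 C11 ketone
Product: 25 C11 alcohol (OH cis to C9 and to the C12 methyl)
Conditions: NaBH4, MeOH/CH2Cl2, −40 → 0 °C
Reagents that add atoms: none
Why: Substrate-controlled ketone reduction: both α-substituents (C9 on C10 and CH3 on C12) shield the concave face, so hydride is delivered from the convex face and the C11 hydroxyl ends cis to both, as in the target.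

**Step 18**
Reactants: 25 C11 alcohol
Product: 26 C11 TBS ether
Conditions: TBSOTf, 2,6-lutidine, CH2Cl2, 0 °C → rt
Reagents that add atoms: tert-butyldimethylsilyl triflate CC(C)(C)[Si](C)(C)OS(=O)(=O)C(F)(F)F
Why: A silyl triflate with a hindered base silylates the crowded secondary alcohol so that C16 can be oxidised selectively afterwards.

**Step 19**
Reactants: 26 benzyl ether
Product: 27 C16 alcohol
Conditions: H2 (1 atm), Pd(OH)2/C, EtOAc, rt
Reagents that add atoms: none
Why: Hydrogenolysis removes the only benzyl ether; no alkene is left, and the silyl ethers and the pivalate are stable.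

**Step 20**
Reactants: 27 C16 alcohol
Product: 28 tricyclic C16 ketone (C15 = CH2)
Conditions: DMP, NaHCO3, CH2Cl2, rt
Reagents that add atoms: none
Why: Dess–Martin oxidation of the only free alcohol restores the C16 carbonyl, which cannot expel the β-oxygen on C2 because the intervening C3 bears no hydrogen.

**Step 21**
Reactants: 28 C16 ketone
Product: 29 15-methylene ketone
Conditions: (CH2O)n, i-Pr2NH·TFA, THF, reflux
Reagents that add atoms: paraformaldehyde (as formaldehyde) C=O
Why: Mannich-type α-methylenation with formaldehyde and a secondary ammonium salt can only take place at C15, the sole enolisable position.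

**Step 22**
Reactants: 29 15-methylene ketone
Product: 30 tricyclic C16 ketone with the C15 methyl axial (Baeyer–Villiger precursor; O6 TBDPS, O8 Piv, O11 TBS)
Conditions: H2 (1 atm), RhCl(PPh3)3 (10 mol %), benzene, rt
Reagents that add atoms: none
Why: Homogeneous hydrogenation with Wilkinson's catalyst reduces the 1,1-disubstituted enone alkene from the face opposite the axial C4 chain on C3, so hydrogen reaches C15 on the side of H14 and the methyl group is pushed into the axial position required by the target, under neutral conditions that do not equilibrate this less stable epimer.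

**Step 23**
Reactants: 30 tricyclic C16 ketone
Product: 32 ε-lactone (oxygen between C16 and C3), via Criegee adduct 31 (not isolated)
Conditions: m-CPBA, Na2HPO4, CH2Cl2, 0 °C → rt
Reagents that add atoms: m-CPBA O=C(OO)c1cccc(Cl)c1
Why: Baeyer–Villiger oxidation: the peracid adds to the C16 carbonyl from the open face anti to the axial C4 chain to give Criegee adduct 31, and the C3–C16 bond, aligned antiperiplanar to the O–O bond, shifts from carbon to oxygen with loss of 3-chlorobenzoate. The closest known reaction type is the peracid ring expansion of α-quaternary cyclohexanones to ε-lactones. No ring is closed end to end: the six-membered carbocycle C1–C14–C15–C16–C3–C2 grows to the seven-membered lactone through a concerted 1,2-shift that makes C3–O and O–C16 and breaks C3–C16. No stereocentre is created, and C3 migrates with retention, so the configuration fixed in step 2 becomes that of the tertiary ether carbon. The selectivity needed is migration of C3 rather than C15; it rests on the higher migratory aptitude of the fully substituted carbon and is helped by relief of the 1,3-diaxial contact between C4 and the C15 methyl and of the strain that a six-membered ring B imposes on this cis/trans/trans-fused tricycle. The phosphate buffer keeps C15 from enolising, and the substrate carries no alkene, free alcohol or electron-rich arene that the peracid could attack.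

**Step 24**
Reactants: 32 ε-lactone
Product: 34 lactol acetate with C8 acetate (C16 epimers), via lactol 33 (not isolated)
Conditions: DIBAL-H (3.3 equiv), CH2Cl2, −78 °C; then pyridine, DMAP, Ac2O, −78 → −20 °C
Reagents that add atoms: acetic anhydride CC(=O)OC(C)=O
Why: Reductive acetylation: DIBAL-H stops at the tetrahedral aluminium lactolate at −78 °C and at the same time cleaves the pivalate, and in situ acylation traps the seven-membered lactol before it can open and converts O8 into the acetate.

**Step 25**
Reactants: 34 lactol acetate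
Product: 35 oxepane (C16 = CH2; C8 acetate)
Conditions: Et3SiH, BF3·OEt2, CH2Cl2, −78 °C
Reagents that add atoms: none
Why: Lewis-acid ionisation of the lactol acetate to the C16 oxocarbenium ion and hydride transfer from the silane (ionic reduction) give the CH2–O–C3 ether, while the primary acetate and the silyl ethers survive at −78 °C.

**Step 26**
Reactants: 35 C8 acetate
Product: 36 C8 alcohol
Conditions: K2CO3 (cat.), MeOH, 0 °C
Reagents that add atoms: none
Why: Base-catalysed transesterification removes the only ester in the molecule.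

**Step 27**
Reactants: 36 C8 alcohol
Product: 37 C8 aldehyde
Conditions: DMP, NaHCO3, CH2Cl2, rt
Reagents that add atoms: none
Why: Buffered Dess–Martin oxidation gives the α-alkoxy aldehyde without epimerising C9, whose substituent in any case sits on the favoured convex face.

**Step 28**
Reactants: 37 C8 aldehyde
Product: 38 (Z)-alkenyl iodide C8H=C7(I)CH3
Conditions: EtPPh3I, n-BuLi, THF, rt; I2, −78 °C; NaHMDS, −20 °C; then 37, −78 °C
Reagents that add atoms: ethyltriphenylphosphonium iodide CC[P+](c1ccccc1)(c1ccccc1)c1ccccc1.[I-]; iodine II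
Why: Stork–Zhao-type Wittig olefination with the α-iodoethylidene ylide is kinetically Z-selective (iodine cis to C9), which fixes the geometry of the C7=C8 alkene.

**Step 29**
Reactants: 38 bis-silyl ether
Product: 39 C6,C11 diol
Conditions: HF·pyridine, pyridine/THF, 0 °C → rt
Reagents that add atoms: none
Why: Fluoride-mediated desilylation removes both silyl ethers and leaves the alkenyl iodide and the cyclic ethers untouched.

**Step 30**
Reactants: 39 diol
Product: 40 C6 aldehyde with free C11 hydroxyl
Conditions: TEMPO (cat.), PhI(OAc)2, CH2Cl2, rt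
Reagents that add atoms: none
Why: Oxoammonium (TEMPO) oxidation is selective for the primary C6 alcohol over the crowded secondary C11 alcohol.

**Step 31**
Reactants: 40 hydroxy aldehyde
Product: 41 C11 acetate iodo aldehyde
Conditions: Ac2O, DMAP, Et3N, CH2Cl2, rt
Reagents that add atoms: acetic anhydride CC(=O)OC(C)=O
Why: DMAP-catalysed acylation esterifies the remaining C11 hydroxyl, and the aldehyde and the alkenyl iodide are inert under these mild conditions.

**Step 32**
Reactants: 41 iodo aldehyde
Product: 43 target CNP0289966.2, via alkenylchromium 42 (not isolated)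
Conditions: CrCl2 (10 equiv), NiCl2 (cat.), DMSO, rt, high dilution
Reagents that add atoms: none
Why: Intramolecular Nozaki–Hiyama–Kishi reaction: nickel-catalysed formation of the alkenylchromium(III) species keeps the Z geometry and tolerates the acetate, and closure of the nine-membered oxonene (C6–C7) should occur with the aldehyde oxygen turned outward from the forming ring, exposing the face that gives the (6R) allylic alcohol.

**Compound list**
1 | 2-methylcyclohexane-1,3-dione | CC1C(=O)CCCC1=O | starting material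
2 | allyl bromide | C=CCBr | starting material
3 | 2-allyl-2-methylcyclohexane-1,3-dione | C=CCC1(C)C(=O)CCCC1=O | intermediate
4 | (2R,3S)-2-allyl-3-hydroxy-2-methylcyclohexan-1-one | O=C1CCC[C@H](O)[C@@]1(C)CC=C | intermediate
5 | (2R,3S)-2-allyl-3-(benzyloxy)-2-methylcyclohexan-1-one | O=C1CCC[C@H](OCc2ccccc2)[C@@]1(C)CC=C | intermediate
6 | B-alkyl-9-BBN adduct of 5 (not isolated) | O=C1CCC[C@H](OCc2ccccc2)[C@@]1(C)CCCB1C2CCCC1CCC2 | intermediate
7 | (2R,3S)-3-(benzyloxy)-2-(3-hydroxypropyl)-2-methylcyclohexan-1-one | O=C1CCC[C@H](OCc2ccccc2)[C@@]1(C)CCCO | intermediate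
8 | TBDPS ether of 7 | O=C1CCC[C@H](OCc2ccccc2)[C@@]1(C)CCCO[Si](c1ccccc1)(c1ccccc1)C(C)(C)C | intermediate
9 | lithium C1 enolate of 8 (not isolated) | [Li]OC1=CCC[C@H](OCc2ccccc2)[C@@]1(C)CCCO[Si](c1ccccc1)(c1ccccc1)C(C)(C)C | intermediate
10 | (5S,6R)-5-(benzyloxy)-6-[3-(TBDPS-oxy)propyl]-6-methylcyclohex-2-en-1-one | O=C1C=CC[C@H](OCc2ccccc2)[C@@]1(C)CCCO[Si](c1ccccc1)(c1ccccc1)C(C)(C)C | intermediate
11 | but-3-en-2-one | CC(=O)C=C | starting material
12 | 2-(tert-butyldimethylsilyloxy)buta-1,3-diene | C=CC(=C)O[Si](C)(C)C(C)(C)C | intermediate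
13 | cis-fused Diels–Alder adduct (H1/H14 cis; not isolated) | O=C1[C@H]2CC=C(O[Si](C)(C)C(C)(C)C)C[C@H]2C[C@H](OCc2ccccc2)[C@@]1(C)CCCO[Si](c1ccccc1)(c1ccccc1)C(C)(C)C | intermediate
14 | trans-fused octalone (H1/H14 trans) | O=C1[C@@H]2CC=C(O[Si](C)(C)C(C)(C)C)C[C@H]2C[C@H](OCc2ccccc2)[C@@]1(C)CCCO[Si](c1ccccc1)(c1ccccc1)C(C)(C)C | intermediate
15 | equatorial C2 alcohol | O[C@H]1[C@@H]2CC=C(O[Si](C)(C)C(C)(C)C)C[C@H]2C[C@H](OCc2ccccc2)[C@@]1(C)CCCO[Si](c1ccccc1)(c1ccccc1)C(C)(C)C | intermediate
16 | hydroxy enone (C12=O, C10=C11) | O[C@H]1[C@@H]2C=CC(=O)C[C@H]2C[C@H](OCc2ccccc2)[C@@]1(C)CCCO[Si](c1ccccc1)(c1ccccc1)C(C)(C)C | intermediate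
17 | magnesium enolate/alkoxide after vinyl addition (not isolated) | Br[Mg]O[C@H]1[C@@H]2[C@H](C=C)C=C(O[Mg]Br)C[C@H]2C[C@H](OCc2ccccc2)[C@@]1(C)CCCO[Si](c1ccccc1)(c1ccccc1)C(C)(C)C | intermediate
18 | C10-vinyl C11=C12 enol triflate | O[C@H]1[C@@H]2[C@H](C=C)C=C(OS(=O)(=O)C(F)(F)F)C[C@H]2C[C@H](OCc2ccccc2)[C@@]1(C)CCCO[Si](c1ccccc1)(c1ccccc1)C(C)(C)C | intermediate
19 | tricyclic iodomethyl tetrahydrofuran | IC[C@@H]1O[C@H]2[C@@H]3[C@H]1C=C(OS(=O)(=O)C(F)(F)F)C[C@H]3C[C@H](OCc1ccccc1)[C@@]2(C)CCCO[Si](c1ccccc1)(c1ccccc1)C(C)(C)C | intermediate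
20 | C8 pivalate enol triflate | CC(C)(C)C(=O)OC[C@@H]1O[C@H]2[C@@H]3[C@H]1C=C(OS(=O)(=O)C(F)(F)F)C[C@H]3C[C@H](OCc1ccccc1)[C@@]2(C)CCCO[Si](c1ccccc1)(c1ccccc1)C(C)(C)C | intermediate
21 | C11=C12(CH3) alkene | CC(C)(C)C(=O)OC[C@@H]1O[C@H]2[C@@H]3[C@H]1C=C(C)C[C@H]3C[C@H](OCc1ccccc1)[C@@]2(C)CCCO[Si](c1ccccc1)(c1ccccc1)C(C)(C)C | intermediate
22 | C11 alkylborane (not isolated) | CC(C)(C)C(=O)OC[C@@H]1O[C@H]2[C@@H]3[C@H]1[C@@H](B)[C@H](C)C[C@H]3C[C@H](OCc1ccccc1)[C@@]2(C)CCCO[Si](c1ccccc1)(c1ccccc1)C(C)(C)C | intermediate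
23 | 11-epi alcohol | CC(C)(C)C(=O)OC[C@@H]1O[C@H]2[C@@H]3[C@H]1[C@@H](O)[C@H](C)C[C@H]3C[C@H](OCc1ccccc1)[C@@]2(C)CCCO[Si](c1ccccc1)(c1ccccc1)C(C)(C)C | intermediate
24 | C11 ketone | CC(C)(C)C(=O)OC[C@@H]1O[C@H]2[C@@H]3[C@H]1C(=O)[C@H](C)C[C@H]3C[C@H](OCc1ccccc1)[C@@]2(C)CCCO[Si](c1ccccc1)(c1ccccc1)C(C)(C)C | intermediate
25 | C11 alcohol (target configuration) | CC(C)(C)C(=O)OC[C@@H]1O[C@H]2[C@@H]3[C@H]1[C@H](O)[C@H](C)C[C@H]3C[C@H](OCc1ccccc1)[C@@]2(C)CCCO[Si](c1ccccc1)(c1ccccc1)C(C)(C)C | intermediate
26 | C11 TBS ether | CC(C)(C)C(=O)OC[C@@H]1O[C@H]2[C@@H]3[C@H]1[C@H](O[Si](C)(C)C(C)(C)C)[C@H](C)C[C@H]3C[C@H](OCc1ccccc1)[C@@]2(C)CCCO[Si](c1ccccc1)(c1ccccc1)C(C)(C)C | intermediate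
27 | C16 alcohol | CC(C)(C)C(=O)OC[C@@H]1O[C@H]2[C@@H]3[C@H]1[C@H](O[Si](C)(C)C(C)(C)C)[C@H](C)C[C@H]3C[C@H](O)[C@@]2(C)CCCO[Si](c1ccccc1)(c1ccccc1)C(C)(C)C | intermediate
28 | C16 ketone, C15 = CH2 | CC(C)(C)C(=O)OC[C@@H]1O[C@H]2[C@@H]3[C@H]1[C@H](O[Si](C)(C)C(C)(C)C)[C@H](C)C[C@H]3CC(=O)[C@@]2(C)CCCO[Si](c1ccccc1)(c1ccccc1)C(C)(C)C | intermediate
29 | 15-methylene ketone | CC(C)(C)C(=O)OC[C@@H]1O[C@H]2[C@@H]3[C@H]1[C@H](O[Si](C)(C)C(C)(C)C)[C@H](C)C[C@H]3C(=C)C(=O)[C@@]2(C)CCCO[Si](c1ccccc1)(c1ccccc1)C(C)(C)C | intermediate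
30 | tricyclic C16 ketone (key-step precursor) | CC(C)(C)C(=O)OC[C@@H]1O[C@H]2[C@@H]3[C@H]1[C@H](O[Si](C)(C)C(C)(C)C)[C@H](C)C[C@H]3[C@@H](C)C(=O)[C@@]2(C)CCCO[Si](c1ccccc1)(c1ccccc1)C(C)(C)C | intermediate
31 | Criegee adduct (not isolated) | CC(C)(C)C(=O)OC[C@@H]1O[C@H]2[C@@H]3[C@H]1[C@H](O[Si](C)(C)C(C)(C)C)[C@H](C)C[C@H]3[C@@H](C)C(O)(OOC(=O)c1cccc(Cl)c1)[C@@]2(C)CCCO[Si](c1ccccc1)(c1ccccc1)C(C)(C)C | intermediate
32 | ε-lactone (key-step product) | CC(C)(C)C(=O)OC[C@@H]1O[C@H]2[C@@H]3[C@H]1[C@H](O[Si](C)(C)C(C)(C)C)[C@H](C)C[C@H]3[C@@H](C)C(=O)O[C@@]2(C)CCCO[Si](c1ccccc1)(c1ccccc1)C(C)(C)C | intermediate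
33 | lactol with free C8 hydroxyl (present as aluminium alkoxides; not isolated) | OC[C@@H]1O[C@H]2[C@@H]3[C@H]1[C@H](O[Si](C)(C)C(C)(C)C)[C@H](C)C[C@H]3[C@@H](C)C(O)O[C@@]2(C)CCCO[Si](c1ccccc1)(c1ccccc1)C(C)(C)C | intermediate
34 | lactol acetate, C8 acetate | CC(=O)OC[C@@H]1O[C@H]2[C@@H]3[C@H]1[C@H](O[Si](C)(C)C(C)(C)C)[C@H](C)C[C@H]3[C@@H](C)C(OC(C)=O)O[C@@]2(C)CCCO[Si](c1ccccc1)(c1ccccc1)C(C)(C)C | intermediate
35 | oxepane, C8 acetate | CC(=O)OC[C@@H]1O[C@H]2[C@@H]3[C@H]1[C@H](O[Si](C)(C)C(C)(C)C)[C@H](C)C[C@H]3[C@@H](C)CO[C@@]2(C)CCCO[Si](c1ccccc1)(c1ccccc1)C(C)(C)C | intermediate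
36 | C8 alcohol | OC[C@@H]1O[C@H]2[C@@H]3[C@H]1[C@H](O[Si](C)(C)C(C)(C)C)[C@H](C)C[C@H]3[C@@H](C)CO[C@@]2(C)CCCO[Si](c1ccccc1)(c1ccccc1)C(C)(C)C | intermediate
37 | C8 aldehyde | O=C[C@@H]1O[C@H]2[C@@H]3[C@H]1[C@H](O[Si](C)(C)C(C)(C)C)[C@H](C)C[C@H]3[C@@H](C)CO[C@@]2(C)CCCO[Si](c1ccccc1)(c1ccccc1)C(C)(C)C | intermediate
38 | (Z)-alkenyl iodide | C/C(I)=C/[C@@H]1O[C@H]2[C@@H]3[C@H]1[C@H](O[Si](C)(C)C(C)(C)C)[C@H](C)C[C@H]3[C@@H](C)CO[C@@]2(C)CCCO[Si](c1ccccc1)(c1ccccc1)C(C)(C)C | intermediate
39 | C6,C11 diol | C/C(I)=C/[C@@H]1O[C@H]2[C@@H]3[C@H]1[C@H](O)[C@H](C)C[C@H]3[C@@H](C)CO[C@@]2(C)CCCO | intermediate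
40 | C6 aldehyde, C11 hydroxyl | C/C(I)=C/[C@@H]1O[C@H]2[C@@H]3[C@H]1[C@H](O)[C@H](C)C[C@H]3[C@@H](C)CO[C@@]2(C)CCC=O | intermediate
41 | C11 acetate iodo aldehyde | C/C(I)=C/[C@@H]1O[C@H]2[C@@H]3[C@H]1[C@H](OC(C)=O)[C@H](C)C[C@H]3[C@@H](C)CO[C@@]2(C)CCC=O | intermediate
42 | alkenylchromium(III) species (not isolated) | C/C([Cr](Cl)Cl)=C/[C@@H]1O[C@H]2[C@@H]3[C@H]1[C@H](OC(C)=O)[C@H](C)C[C@H]3[C@@H](C)CO[C@@]2(C)CCC=O | intermediate
43 | CNP0289966.2 | CC(=O)O[C@H]1[C@@H]2[C@@H]3[C@@H](C[C@H]1C)[C@@H](C)CO[C@@]1(C)CC[C@@H](O)/C(C)=C\[C@@H]2O[C@@H]31 | target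

**Total steps:** 32. **Longest linear sequence:** 31 (steps 1–6 and 8–32; step 7 is a one-step branch).

**Steps most likely to fail**

1. **Step 23 (key step).**
   - What may go wrong: peracid addition to a carbonyl flanked by a quaternary carbon and by a carbon carrying an axial methyl may be slow. Acid-catalysed enolisation could then erode C15, or C15 could migrate in competition with C3.
   - Fallback: the oxygen is inserted before C15 is methylated, setting out from ketone 28.
   - m-CPBA/Na2HPO4 acts on this less hindered ketone, where the fully substituted carbon competes only with a CH2 group. This should give the 15-demethyl ε-lactone F1.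
   - LDA then MeI alkylates the lactone enolate from the face away from C13 and should give the 15-epi ε-lactone F2.
   - Renewed enolisation with LDA and kinetic protonation by a hindered phenol from the same open face inverts C15. The sequence comes back to the route at 32.

2. **Step 22.**
   - What may go wrong: the face selectivity of hydrogen delivery may be poor, the exocyclic alkene may migrate into the ring, or the less stable axial methyl epimer may equilibrate.
   - Fallback: C15 is built by alkylation and then inverted by kinetic protonation, setting out from ketone 28.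
   - LDA then MeI should give the 15-epi ketone F3 (equatorial methyl), because the axial C4 chain blocks the other face.
   - Deprotonation with KHMDS and a quench at −78 °C with 2,6-di-tert-butyl-4-methylphenol delivers the proton from that same unblocked face. The sequence comes back to the route at 30.

3. **Step 2.**
   - What may go wrong: reduction may take place mainly from the methyl side of the dione, so that only ketols with the hydroxyl cis to the allyl group are formed.
   - Fallback: carbinol and ketone are exchanged, setting out from dione 3.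
   - Baker's yeast gives the (2S,3S) ketol F4, in which the carbinol carbon is C2.
   - Hydroxyl-directed reduction with Me4NBH(OAc)3 gives the anti diol F5.
   - I2/NaHCO3 engages only the hydroxyl that is cis to the allyl group and gives the bicyclic iodoether F6.
   - Benzyl trichloroacetimidate/TfOH protects the remaining C16 hydroxyl as the benzyl ether F7.
   - Zn/AcOH reopens the iodoether to the hydroxy alkene F8.
   - Dess–Martin oxidation of the freed C2 hydroxyl comes back to the route at 5.

**Further compounds**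
F1 | step 23 | 15-demethyl ε-lactone | CC(C)(C)C(=O)OC[C@@H]1O[C@H]2[C@@H]3[C@H]1[C@H](O[Si](C)(C)C(C)(C)C)[C@H](C)C[C@H]3CC(=O)O[C@@]2(C)CCCO[Si](c1ccccc1)(c1ccccc1)C(C)(C)C
F2 | step 23 | 15-epi ε-lactone | CC(C)(C)C(=O)OC[C@@H]1O[C@H]2[C@@H]3[C@H]1[C@H](O[Si](C)(C)C(C)(C)C)[C@H](C)C[C@H]3[C@H](C)C(=O)O[C@@]2(C)CCCO[Si](c1ccccc1)(c1ccccc1)C(C)(C)C
F3 | step 22 | 15-epi ketone | CC(C)(C)C(=O)OC[C@@H]1O[C@H]2[C@@H]3[C@H]1[C@H](O[Si](C)(C)C(C)(C)C)[C@H](C)C[C@H]3[C@H](C)C(=O)[C@@]2(C)CCCO[Si](c1ccccc1)(c1ccccc1)C(C)(C)C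
F4 | step 2 | (2S,3S)-2-allyl-3-hydroxy-2-methylcyclohexan-1-one | O=C1CCC[C@H](O)[C@]1(C)CC=C
F5 | step 2 | anti 2-allyl-2-methylcyclohexane-1,3-diol (C2–OH cis, C16–OH trans to allyl) | O[C@H]1CCC[C@H](O)[C@]1(C)CC=C
F6 | step 2 | bicyclic iodoether (C2–O–C5; C5 epimers) | O[C@H]1CCC[C@@H]2OC(CI)C[C@]12C
F7 | step 2 | C16 benzyl ether of the iodoether | c1ccccc1CO[C@H]1CCC[C@@H]2OC(CI)C[C@]12C
F8 | step 2 | hydroxy alkene (C2–OH free, C16–OBn) | c1ccccc1CO[C@H]1CCC[C@H](O)[C@]1(C)CC=C
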